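**Plan**

1. Numbering and cuts: ring A is the arene, ring B the lactone (C1 carbonyl, O2, C3, C4), and the side chain runs C1'–C5' from C3, with C4' carrying the ester oxygen. The retrosynthesis cuts, in order, the protecting groups (two aryl benzyl ethers, one primary silyl ether), then C1'=C2' after adding unsaturation (cross-metathesis), then the lactone O2–C3 bond, then the mevalonate ester C–O bond, then the benzylic C4–C3 bond.
2. Enabling feature: C3 of ring B lies between benzylic C4 and side-chain C1'. Written with a C1'=C2' vinyl group, O2–C3 is a branched allylic ester bond of the ring-A carboxylic acid. The allyl unit C3–C1'–C2' is an isomer of the terminal alkyne of a but-3-ynyl arm ortho to CO2H, so an achiral alkynoic acid can be isomerised to the vinyl lactone by a chiral rhodium hydride with no co-product.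
3. Forward order: ring A is elaborated (ortho-methylation, exchange of methyl for benzyl ethers, lateral propargylation) to the alkynoic acid, and ring B closes in the key step. The side chain, pre-assembled as the (S)-pent-4-en-2-yl mevalonate, is joined through the vinyl helper by cross-metathesis. Desilylation and one hydrogenation, which removes the helper C=C and both benzyl ethers, finish the route.
4. Stereochemistry: C3 comes from the chiral diphosphine on rhodium (catalyst control), C4' from (S)-pent-4-en-2-ol and the quaternary carbinol from (R)-mevalonolactone (both chiral pool, no bond to either centre is broken later).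

Key step: step 5

Remark: the sense of induction of the rhodium/diphosphine catalyst is assigned by analogy with intermolecular couplings. The (R,R) ligand is written, and its mirror image would be used if the sense proves opposite.

**Route**

Step 1
Reactants: 1 2,5-dimethoxybenzoic acid
Product: 2 3,6-dimethoxy-2-methylbenzoic acid
Conditions: sec-BuLi (2.2 equiv), TMEDA, THF, −78 °C; MeI, −78 °C → rt; aq. HCl
Reagents that add atoms: iodomethane, CI
Why: Directed ortho-metalation, in which the lithium carboxylate directs sec-butyllithium/TMEDA to C6, the only position ortho to both the carboxylate and a methoxy group, and the aryllithium is then C-methylated.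

Step 2
Reactants: 2 3,6-dimethoxy-2-methylbenzoic acid
Product: 3 3,6-dihydroxy-2-methylbenzoic acid
Conditions: BBr3 (3.5 equiv), CH2Cl2, −78 °C → rt; H2O
Reagents that add atoms: none
Why: Lewis acid demethylation of both aryl methyl ethers by BBr3 frees the hydroquinone so that it can carry hydrogenolysable benzyl ethers instead.

Step 3
Reactants: 3 3,6-dihydroxy-2-methylbenzoic acid
Product: 5 3,6-bis(benzyloxy)-2-methylbenzoic acid, via benzyl ester 4 (not isolated)
Conditions: BnBr (3.5 equiv), K2CO3, DMF, N2, 60 °C; then KOH, H2O/EtOH, 90 °C; aq. HCl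
Reagents that add atoms: benzyl bromide, BrCc1ccccc1; potassium hydroxide, [K+].[OH-]
Why: Williamson O-benzylation of both phenols and the carboxylate, followed by forced saponification of the hindered benzyl ester, should give the acid with base-stable phenol protection.

Step 4
Reactants: 5 3,6-bis(benzyloxy)-2-methylbenzoic acid
Product: 7 3,6-bis(benzyloxy)-2-(but-3-yn-1-yl)benzoic acid, via C-silyl alkyne 6 (not isolated)
Conditions: LiN(iPr)2 (2.3 equiv), THF, −78 → 0 °C; BrCH2C≡CSiMe3, −78 °C → rt; then K2CO3, MeOH, rt; aq. HCl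
Reagents that add atoms: 3-bromo-1-(trimethylsilyl)prop-1-yne, C[Si](C)(C)C#CCBr
Why: Lateral lithiation of the ortho-toluic acid gives a carboxylate-stabilised benzylic dianion that is C-alkylated in SN2 fashion by the propargylic bromide (the silyl cap blocks proton transfer and SN2' attack), and basic methanol then removes the C-silyl group.

Step 5
Reactants: 7 3,6-bis(benzyloxy)-2-(but-3-yn-1-yl)benzoic acid
Product: 8 (3S)-5,8-bis(benzyloxy)-3-ethenyl-3,4-dihydro-1H-isochromen-1-one
Conditions: [RhCl(cod)]2 (2.5 mol %), (R,R)-Cp-DIOP (6 mol %), ClCH2CH2Cl (0.05 M), 70 °C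
Reagents that add atoms: none
Why: Oxidative addition of the carboxylic acid O–H to monovalent rhodium gives a rhodium hydride that isomerises the terminal alkyne through the allene Ar–CH2–CH=C=CH2 to a rhodium allyl spanning C3, C1' and C2', and the carboxylate oxygen then bonds to the substituted terminus C3 by C–O reductive elimination, so the step is an isomerisation without co-product. The closest known reaction type is the rhodium/DIOP-catalysed redox-neutral coupling of terminal alkynes or allenes with carboxylic acids to branched allylic esters, including its lactone-forming intramolecular versions. Ring B closes in a 6-exo mode (oxygen onto the near allyl terminus, vinyl group left outside the ring), whereas attack at C2' would need an eight-membered ring. The new stereocentre C3 is controlled by the C2-symmetric diphosphine on rhodium, which differentiates the two faces of the allyl unit in the C–O bond-forming step; the 3S descriptor of 8 is the spatial arrangement of 3R in the target. The step needs branched over linear regioselectivity and must outrun β-hydride loss from the benzylic C4–H (which would give a 1-aryl-1,3-diene) and intermolecular esterification; the ortho position of the carboxyl group on ring A, which reaches only C3 through a six-membered transition state, together with dilution should secure both.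

Step 6
Reactants: 9 (R)-mevalonolactone
Product: 12 (3R)-5-[(tert-butyldimethylsilyl)oxy]-3-hydroxy-3-methylpentanoic acid, via potassium mevalonate 10 (not isolated), via bis-silyl derivative 11 (not isolated)
Conditions: KOH (1.05 equiv), H2O, rt, then freeze-dry; TBSCl (2.5 equiv), imidazole, DMF, rt; K2CO3, MeOH/THF/H2O, rt; aq. HCl to pH 4
Reagents that add atoms: potassium hydroxide, [K+].[OH-]; tert-butyldimethylsilyl chloride, CC(C)(C)[Si](C)(C)Cl
Why: Hydroxide opens the lactone, silylation caps the primary hydroxyl and the carboxylate (the tertiary hydroxyl is too hindered), and mild carbonate hydrolysis cleaves only the labile silyl ester, leaving the quaternary stereocentre untouched.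

Step 7
Reactants: 12 (3R)-5-[(tert-butyldimethylsilyl)oxy]-3-hydroxy-3-methylpentanoic acid; 13 (S)-pent-4-en-2-ol
Product: 14 (2S)-pent-4-en-2-yl (3R)-5-[(tert-butyldimethylsilyl)oxy]-3-hydroxy-3-methylpentanoate
Conditions: EDC·HCl (1.5 equiv), DMAP (0.3 equiv), CH2Cl2, 0 °C → rt
Reagents that add atoms: none
Why: Steglich esterification acylates the secondary alcohol with retention at both stereocentres, the tertiary β-hydroxyl being too hindered to compete.

Step 8
Reactants: 8 (3S)-5,8-bis(benzyloxy)-3-ethenyl-3,4-dihydro-1H-isochromen-1-one; 14 (2S)-pent-4-en-2-yl (3R)-5-[(tert-butyldimethylsilyl)oxy]-3-hydroxy-3-methylpentanoate (2 equiv)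
Product: 15 (2S,4E)-5-[(3S)-5,8-bis(benzyloxy)-1-oxo-3,4-dihydro-1H-isochromen-3-yl]pent-4-en-2-yl (3R)-5-[(tert-butyldimethylsilyl)oxy]-3-hydroxy-3-methylpentanoate
Conditions: second-generation Hoveyda–Grubbs catalyst, RuCl2(H2IMes)(=CH-C6H4-2-OiPr) (5 mol %), 1,4-benzoquinone (10 mol %), CH2Cl2, 40 °C
Reagents that add atoms: none
Why: Olefin cross-metathesis between the slowly homodimerising, allylically oxygenated vinyl lactone and an excess of the unhindered homoallylic ester should join the two halves with loss of ethene, touching no stereocentre; the E/Z ratio is irrelevant because the alkene is hydrogenated in step 10.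

Step 9
Reactants: 15 (2S,4E)-5-[(3S)-5,8-bis(benzyloxy)-1-oxo-3,4-dihydro-1H-isochromen-3-yl]pent-4-en-2-yl (3R)-5-[(tert-butyldimethylsilyl)oxy]-3-hydroxy-3-methylpentanoate
Product: 16 (2S,4E)-5-[(3S)-5,8-bis(benzyloxy)-1-oxo-3,4-dihydro-1H-isochromen-3-yl]pent-4-en-2-yl (3R)-3,5-dihydroxy-3-methylpentanoate
Conditions: HF·pyridine, pyridine/THF, 0 °C → rt
Reagents that add atoms: none
Why: Buffered fluoride cleaves the primary silyl ether without the base that would trigger translactonisation of the freed 5-hydroxyl onto the ester.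

Step 10
Reactants: 16 (2S,4E)-5-[(3S)-5,8-bis(benzyloxy)-1-oxo-3,4-dihydro-1H-isochromen-3-yl]pent-4-en-2-yl (3R)-3,5-dihydroxy-3-methylpentanoate
Product: 17 aspergimarin C, (2S)-5-[(3R)-5,8-dihydroxy-1-oxo-3,4-dihydro-1H-isochromen-3-yl]pentan-2-yl (3R)-3,5-dihydroxy-3-methylpentanoate
Conditions: H2 (1 atm), 10% Pd/C, EtOAc, rt
Reagents that add atoms: none
Why: Heterogeneous hydrogenation saturates the helper alkene and hydrogenolyses both aryl benzyl ethers under neutral conditions, leaving the esters, the tertiary alcohol and all three stereocentres untouched (C3 changes descriptor from S to R only because the side chain loses CIP priority on saturation).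

**Compound list**

1 | 2,5-dimethoxybenzoic acid | COc1ccc(OC)c(C(=O)O)c1 | starting material
2 | 3,6-dimethoxy-2-methylbenzoic acid | COc1ccc(OC)c(C(=O)O)c1C | intermediate
3 | 3,6-dihydroxy-2-methylbenzoic acid | Cc1c(O)ccc(O)c1C(=O)O | intermediate
4 | benzyl 3,6-bis(benzyloxy)-2-methylbenzoate | Cc1c(OCc2ccccc2)ccc(OCc2ccccc2)c1C(=O)OCc1ccccc1 | intermediate
5 | 3,6-bis(benzyloxy)-2-methylbenzoic acid | Cc1c(OCc2ccccc2)ccc(OCc2ccccc2)c1C(=O)O | intermediate
6 | 3,6-bis(benzyloxy)-2-[4-(trimethylsilyl)but-3-yn-1-yl]benzoic acid | C[Si](C)(C)C#CCCc1c(OCc2ccccc2)ccc(OCc2ccccc2)c1C(=O)O | intermediate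
7 | 3,6-bis(benzyloxy)-2-(but-3-yn-1-yl)benzoic acid | C#CCCc1c(OCc2ccccc2)ccc(OCc2ccccc2)c1C(=O)O | intermediate
8 | (3S)-5,8-bis(benzyloxy)-3-ethenyl-3,4-dihydro-1H-isochromen-1-one | C=C[C@@H]1Cc2c(OCc3ccccc3)ccc(OCc3ccccc3)c2C(=O)O1 | intermediate
9 | (R)-mevalonolactone, (4R)-4-hydroxy-4-methyloxan-2-one | C[C@@]1(O)CCOC(=O)C1 | starting material
10 | potassium (3R)-3,5-dihydroxy-3-methylpentanoate | [K+].[O-]C(=O)C[C@](C)(O)CCO | intermediate
11 | tert-butyldimethylsilyl (3R)-5-[(tert-butyldimethylsilyl)oxy]-3-hydroxy-3-methylpentanoate | CC(C)(C)[Si](C)(C)OC(=O)C[C@](C)(O)CCO[Si](C)(C)C(C)(C)C | intermediate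
12 | (3R)-5-[(tert-butyldimethylsilyl)oxy]-3-hydroxy-3-methylpentanoic acid | OC(=O)C[C@](C)(O)CCO[Si](C)(C)C(C)(C)C | intermediate
13 | (S)-pent-4-en-2-ol | C[C@@H](CC=C)O | starting material
14 | (2S)-pent-4-en-2-yl (3R)-5-[(tert-butyldimethylsilyl)oxy]-3-hydroxy-3-methylpentanoate | C[C@@H](CC=C)OC(=O)C[C@](C)(O)CCO[Si](C)(C)C(C)(C)C | intermediate
15 | (2S,4E)-5-[(3S)-5,8-bis(benzyloxy)-1-oxo-3,4-dihydro-1H-isochromen-3-yl]pent-4-en-2-yl (3R)-5-[(tert-butyldimethylsilyl)oxy]-3-hydroxy-3-methylpentanoate | C[C@@H](C/C=C/[C@@H]1Cc2c(OCc3ccccc3)ccc(OCc3ccccc3)c2C(=O)O1)OC(=O)C[C@](C)(O)CCO[Si](C)(C)C(C)(C)C | intermediate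
16 | (2S,4E)-5-[(3S)-5,8-bis(benzyloxy)-1-oxo-3,4-dihydro-1H-isochromen-3-yl]pent-4-en-2-yl (3R)-3,5-dihydroxy-3-methylpentanoate | C[C@@H](C/C=C/[C@@H]1Cc2c(OCc3ccccc3)ccc(OCc3ccccc3)c2C(=O)O1)OC(=O)C[C@](C)(O)CCO | intermediate
17 | aspergimarin C, (2S)-5-[(3R)-5,8-dihydroxy-1-oxo-3,4-dihydro-1H-isochromen-3-yl]pentan-2-yl (3R)-3,5-dihydroxy-3-methylpentanoate | C[C@@H](CCC[C@@H]1Cc2c(O)ccc(O)c2C(=O)O1)OC(=O)C[C@](C)(O)CCO | target

**Step count and risks**

Total step count: 10. Longest linear sequence: 8 (steps 1–5, 8, 9, 10).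

Steps most likely to fail:

Step 5. The process at risk is the selectivity of the rhodium allyl: insufficient facial discrimination in the C–O bond formation, or diversion by β-hydride loss to a conjugated diene and by intermolecular esterification. The fallback sets C3 by hydrogenation instead of C–O bond formation; it sets out from 4 and comes back at 17. Benzyl ester 4 is isolated before the hydroxide treatment of step 3 and deprotonated at the benzylic methyl with LiN(iPr)2 (THF, −78 °C). The anion is acylated with (6S)-6-methyloxan-2-one ((S)-δ-hexalactone), and the resulting ketone enolate closes onto the benzyl ester to give 5,8-bis(benzyloxy)-3-[(4S)-4-hydroxypentyl]-1H-isochromen-1-one F1. Enantioselective hydrogenation of the C3=C4 enol-lactone double bond of F1 follows, with a chiral ruthenium N-heterocyclic carbene catalyst generated from Ru(cod)(2-methylallyl)2, an enantiopure C2-symmetric imidazolinium salt and KOtBu under H2, the ligand antipode being chosen for 3R. This should give (3R)-5,8-bis(benzyloxy)-3-[(4S)-4-hydroxypentyl]-3,4-dihydro-1H-isochromen-1-one F2. Steglich esterification of F2 with acid 12 gives (2S)-5-[(3R)-5,8-bis(benzyloxy)-1-oxo-3,4-dihydro-1H-isochromen-3-yl]pentan-2-yl (3R)-5-[(tert-butyldimethylsilyl)oxy]-3-hydroxy-3-methylpentanoate F3. Hydrogenolysis (H2, Pd/C, EtOAc) gives (2S)-5-[(3R)-5,8-dihydroxy-1-oxo-3,4-dihydro-1H-isochromen-3-yl]pentan-2-yl (3R)-5-[(tert-butyldimethylsilyl)oxy]-3-hydroxy-3-methylpentanoate F4, and HF·pyridine then gives 17.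

Step 8. The process at risk is the metathesis itself: slow turnover of the allylically oxygenated vinyl group against homodimerisation of the bulky hydroxy ester partner, or ruthenium hydride migration of the double bond into conjugation with the lactone oxygen. The fallback changes the order of bond formation so that the C=C bond is made with a small partner and the ester bond afterwards; it sets out from 8 and comes back at 15. Vinyl lactone 8 is cross-metathesised with an excess of the free alcohol 13 (same ruthenium catalyst) to give (3S)-5,8-bis(benzyloxy)-3-[(1E,4S)-4-hydroxypent-1-en-1-yl]-3,4-dihydro-1H-isochromen-1-one F5. F5 is then acylated with acid 12 (EDC·HCl, DMAP, CH2Cl2) to give 15, which bypasses ester 14.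

Step 10. The process at risk is hydrogenolysis of the allylic C3–O lactone bond on palladium before the alkene is saturated, which would open ring B and destroy the C3 stereocentre. The fallback separates the two reductions; it sets out from 16 and comes back at 17. The alkene of 16 is first saturated with diimide (2-nitrobenzenesulfonyl hydrazide, Et3N, CH2Cl2, rt), which cannot cleave C–O bonds, to give (2S)-5-[(3R)-5,8-bis(benzyloxy)-1-oxo-3,4-dihydro-1H-isochromen-3-yl]pentan-2-yl (3R)-3,5-dihydroxy-3-methylpentanoate F6. F6, which no longer has an allylic C–O bond, is then debenzylated with H2 and Pd/C to give 17.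

Further compounds
F1 | step 5 | 5,8-bis(benzyloxy)-3-[(4S)-4-hydroxypentyl]-1H-isochromen-1-one | C[C@@H](CCCC1=Cc2c(OCc3ccccc3)ccc(OCc3ccccc3)c2C(=O)O1)O
F2 | step 5 | (3R)-5,8-bis(benzyloxy)-3-[(4S)-4-hydroxypentyl]-3,4-dihydro-1H-isochromen-1-one | C[C@@H](CCC[C@@H]1Cc2c(OCc3ccccc3)ccc(OCc3ccccc3)c2C(=O)O1)O
F3 | step 5 | (2S)-5-[(3R)-5,8-bis(benzyloxy)-1-oxo-3,4-dihydro-1H-isochromen-3-yl]pentan-2-yl (3R)-5-[(tert-butyldimethylsilyl)oxy]-3-hydroxy-3-methylpentanoate | C[C@@H](CCC[C@@H]1Cc2c(OCc3ccccc3)ccc(OCc3ccccc3)c2C(=O)O1)OC(=O)C[C@](C)(O)CCO[Si](C)(C)C(C)(C)C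
F4 | step 5 | (2S)-5-[(3R)-5,8-dihydroxy-1-oxo-3,4-dihydro-1H-isochromen-3-yl]pentan-2-yl (3R)-5-[(tert-butyldimethylsilyl)oxy]-3-hydroxy-3-methylpentanoate | C[C@@H](CCC[C@@H]1Cc2c(O)ccc(O)c2C(=O)O1)OC(=O)C[C@](C)(O)CCO[Si](C)(C)C(C)(C)C
F5 | step 8 | (3S)-5,8-bis(benzyloxy)-3-[(1E,4S)-4-hydroxypent-1-en-1-yl]-3,4-dihydro-1H-isochromen-1-one | C[C@@H](C/C=C/[C@@H]1Cc2c(OCc3ccccc3)ccc(OCc3ccccc3)c2C(=O)O1)O
F6 | step 10 | (2S)-5-[(3R)-5,8-bis(benzyloxy)-1-oxo-3,4-dihydro-1H-isochromen-3-yl]pentan-2-yl (3R)-3,5-dihydroxy-3-methylpentanoate | C[C@@H](CCC[C@@H]1Cc2c(OCc3ccccc3)ccc(OCc3ccccc3)c2C(=O)O1)OC(=O)C[C@](C)(O)CCO
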